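My unit was the turnover: one substrate lost, one reagent used and one product made, counted in percent of the substrate charged. The reagent was never read, so one reagent per turnover was my assumption.

- eta: substrate 0.020 M; reagent 0.016 M; initiator 0.24 mM; radical scavenger 0.20 mM; the very flask that is asked about, followed so far
- flask: substrate 0.020 M; reagent 0.0160 M; initiator 0.24 mM; radical scavenger 0.20 mM; time 10 h

eta run (percent of the substrate charged)

| time / h | substrate / % | product / % |
|---|---|---|
| 0.250 | 99.6 | 0.4 |
| 0.833 | 98.8 | 1.1 |
| 1.33 | 47.8 | 52.5 |
| 2.00 | 24.2 | 75.3 |
| 3.00 | 20.0 | 79.4 |
| 4.00 | 18.9 | 80.1 |
| 5.00 | 19.0 | 80.3 |

(scatter of a reading: 0.3 percentage points)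

* the state of affairs at 10 h: stopped, and by what, or still going (all of the substrate has reacted / forward and back rates have come level / the reagent has run out first / it is still moving)
* part of the substrate gone at 10 h
* the product standing at 10 h, as a percentage of the substrate charged

- the reaction counts as stopped when no species that holds the substrate changes by six tenths of a point or more over the second half of the time

The charges give the count at once:

ceiling = [reagent] / [substrate], as charged = 0.0160 M / 0.020 M = 80.0 %

I called this the turnover ceiling: the product that the reagent can pay for, if the reagent is the limiting reagent.

In the first instants the eta run barely turned over, with 1.1 % of product at 0.833 h. I took this for an induction period, in which the radical scavenger, charged at 0.20 mM, stopped the chains that the initiator began.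

In the middle, the eta run made 51 percentage points of product by 1.33 h, far faster than before, while substrate fell 51 points, so the count ran close to one for one. At 2.00 h, with 75.3 % of product, the ceiling left room for 4.7 points.

At the end, product in the eta run moved 0.2 points from 4.00 h to 5.00 h, and a repeated reading scatters by 0.3 points. It stood at 80.3 % on the ceiling, with 19.0 % of substrate still present. So I expected the flask to have stopped by 10 h for want of reagent, with product at the ceiling and substrate gone as read late:

substrate gone = mean of the last two readings = 81.0 %

That reading lies 1 point above the ceiling, so I allowed for a little substrate going elsewhere than to product.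

The forecast gave the reagent has run out first, 80.5 % gone and 80 % of product, holding that “product is capped at 80%”.

The flask gave the reagent has run out first, 81.4 % gone and 80.0 % of product.

    substrate + second chain carrier → released group + first chain carrier (k = 2.60 × 10⁵ M⁻¹ s⁻¹)
    reagent + first chain carrier → product + second chain carrier (k = 1.70 × 10⁵ M⁻¹ s⁻¹)
    second chain carrier + radical scavenger → ended chains B (k = 1.10 × 10⁹ M⁻¹ s⁻¹)
    initiator → 2 initiating radical (k = 1.50 × 10⁻⁴ s⁻¹)
    2 first chain carrier → ended chains A (k = 7.50 × 10⁸ M⁻¹ s⁻¹)
    substrate + initiating radical → capped initiator + first chain carrier (k = 7.70 × 10⁶ M⁻¹ s⁻¹)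

At 10.0 h the flask had 0 % of its reagent charge left, and its product of 80.0 % stood level with the ceiling of 80.0 %. The same count goes on a neighbour flask, charged with 0.080 M of substrate and the reagent unchanged:

ceiling = 0.0160 M / 0.080 M = 20.0 %

At 10.0 h that neighbour flask held 20.0 % of product, with 0 % of its reagent left and 79.7 % of its substrate still standing.

The numbers in the tables are simulated from invented constants; noise was put on by code.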